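Remark: all cyclopentane intermediates are described with the atom numbering of the target 20 (C1 allyl carbon, C5 methoxy carbon, C6 aryl carbon, C7 methyl carbon, C8 carbonyl carbon). Compounds 1, 5, 12 and 14 are taken as commercial; 13 and 16 are made and used fresh.

## Analysis of the target

The target 20 is a bicyclo[3.2.1]oct-2-en-8-one: a cyclopentanone (C1, C8, C5, C6, C7) bridged between C1 and C5 by the three-carbon unit C2=C3(OMe)–C4(OAc). It has five stereocentres, four of them contiguous (C4–C5–C6–C7). The two bridgeheads C1 (allyl) and C5 (methoxy) are fully substituted carbons on either side of the C8 ketone.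

On the cyclopentanone the C6 aryl group is exo (anti to the three-carbon bridge, cis to the C5 methoxy group). The C7 methyl group is endo and trans to the aryl group. The configuration of C1 is tied to that of C5 by the bridge. The C4 acetoxy group lies on the side of the C8 carbonyl, anti to C6 across the C4–C5 bond.

Sensitive groups are the enol ether C2=C3 (acid), the allylic acetate next to it (ionisation; retro-aldol cleavage of C4–C5 once it is a free β-hydroxy ketone under base), the terminal alkene and the electron-rich dimethoxyphenyl ring (oxidants).

The difficulty is the density of substitution around one ketone. The C4 carbinol centre would also be hard to correct late, because hydride should reach a C4 ketone in the bicycle from the open face next to C8 and put the oxygen on the wrong side.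

The strategy rests on reading the cyclopentanone as a vicinally difunctionalised enone. C6 is β and C5 is α to the C8 carbonyl, the C4–C5 bond is an aldol bond, and the last bond, C1–C2, joins the only enolisable carbon to the terminus of an enol ether.

## Retrosynthetic reasoning

**C1–C2 (20 ⇒ 19).** The bridge is cut between the bridgehead C1 and the vinylic carbon C2, giving the monocyclic acetate 19. C1 is the only α-carbon of 19 that carries a hydrogen. The C2=C3 enol ether of 20 is the oxidation level that results when a carbon radical adds to the CH2 terminus of a 2-methoxyallyl unit and the adduct radical is oxidised and loses a proton. The forward step must therefore generate the C1 radical oxidatively, close 6-endo, and spare the enol ether and the arene.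

**Acetyl group (19 ⇒ 18).** The acetate is put on the aldol 18 just before the oxidative step. As an ester the β-oxygen can no longer trigger retro-aldol cleavage of the congested C4–C5 bond.

**C6–aryl and C4–C5 (18 ⇒ 11 + 13 + 16).** Both bonds flank one enolate position, so they are cut together. The aryl group comes from the Grignard reagent 13 as a conjugate nucleophile at C6 of the methoxy enone 11, and C4 comes from 2-methoxyacrolein 16 as the aldol acceptor at C5. This removes any separate enolate regiochemistry problem, because the enolate is born at C8/C5 and trapped as the silyl enol ether 17. It also loads three stereocentres and all three bridge carbons in one operation. The forward step must add anti to the C7 methyl group, react anti to the new aryl group, and set C4 by the topology of the aldol transition state.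

**C5–OMe (11 ⇒ 10 ⇒ 9).** The methoxy group on the α-carbon of the enone is traced to the epoxy ketone 10 and so to the enone 9. An alkoxide opens the epoxide at the α-carbon and water is lost. This is regiospecific, unlike O-alkylation of a 1,2-dione, whose enol would move to the more substituted side.

**C5=C6 and C1–allyl (9 ⇒ 7 ⇒ 6 ⇒ 4 + 5).** The enone is traced to the ketone 7 by dehydrogenation on the unsubstituted side. The allyl group of 7 is cut next to an ester: in the keto ester 4 the carbon between the two carbonyl groups is the only nucleophilic site, so allyl bromide 5 is placed next to the methyl-bearing carbon without a regiochemical question. The ester is then removed from 6.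

**Ring contraction (4 ⇒ 3 ⇒ 1).** The methylcyclopentanone keto ester comes from (R)-pulegone 1 by Favorskii contraction to 3 and cleavage of the isopropylidene group. The C7 stereocentre is taken from the chiral pool and every later centre is set relative to it.

**Side components (13 ⇐ 12; 16 ⇐ 14 through 15).** The Grignard reagent comes from the aryl bromide 12. The enal comes from the acetal 14 by hydrolysis to 15 and α-methylenation.

## Alternatives that were turned down

**Alternative 1:** The cyclopentanone is cut at C5–C6 and C1–C8. A Lewis acid opens the donor–acceptor cyclopropane A1, the silyl ketene acetal A2 attacks the benzylic carbon with inversion, and the malonate carbon closes on the oxocarbenium carbon to give the keto diester A3.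
- For: the ring is made convergently with the aryl group in place, and C6 is set stereospecifically from an enantioenriched cyclopropane, independently of C7. On that point it is stronger than the chosen route, where C6 depends on the directing power of one methyl group.
- Against: inversion at C6 with retention at C7 means the trans aryl/methyl relationship must come from the cis-cyclopropane, the less accessible isomer. A3 also carries a geminal diester at C1 and a still enolisable CH(OMe) at C5. One ester must be removed, the allyl group introduced, C5 quaternised with the three-carbon unit and the bridge closed.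
- Comparison: the hardest problems of the target (quaternary C5, C4, C1–C2) lie after the key step and cost at least five or six further steps. The chosen route merges the arylation of C6 with the quaternisation of C5.

**Alternative 2:** The bond C1–C7 is cut. A tin hydride turns the selenide A4 into a tertiary α-keto radical that adds 5-exo to the vinyl group on C6, closing the cyclopentanone and leaving the methyl group in the dione A5.
- For: a Claisen rearrangement through a chair sets C5 and C6 together, radical closures tolerate congestion, and a 4-substituted hexenyl radical should give the trans aryl/methyl pair.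
- Against: in the precursor of A4 the two carbonyl arms of the 2-substituted 1,3-dione are diastereotopic. Which arm receives the allyl and selanyl groups decides whether the aryl group ends up exo or endo, and nothing in the structure directs this choice. A5 also has a saturated bridge at the wrong oxidation level. The C3 enol ether must be built by oxidation next to C4, then C4 reduced in the presence of C8 with the right facial sense and acetylated.
- Comparison: that is four or more steps after the key step, with the same C4 problem as Alternative 3. In the chosen route 2-methoxyacrolein 16 delivers C2–C4 at the final oxidation level, and two steps follow the key step.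

**Alternative 3:** The bond C5–C6 is cut and C6 is reattached to the enol oxygen. Acid ionises the benzylic C–O bond of the 3a-allyl hydrobenzofuranone A6, and the freed 2-methoxy-1,3-diketone enol captures the cation through C5 to give the bicyclic enedione A7.
- For: this is the shortest route. All carbons and both quaternary centres are present before the key step and the bicycle forms in one cationic step. In step economy and convergence it is stronger than the chosen strategy.
- Against: the absolute configuration rests on making the quaternary allyl-bearing carbon of A6 enantioselectively in a dearomatising rearrangement. C6 is set in a cation capture with only weak bias. A7 must then be reduced at C4 in the presence of C8, with hydride entering from the more hindered endo face to place the oxygen on the C8 side. This is the step most likely to give the C4 epimer.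
- Comparison: the chosen strategy takes absolute configuration from 1 and sets C4 in an acyclic aldol step before the bicycle exists. A wrong outcome there can still be corrected by oxidation and chelation-controlled reduction.

Key step: step 10

## Route

Step 1
Reactants: 1 (R)-pulegone
Product: 3 methyl (5R)-5-methyl-2-(propan-2-ylidene)cyclopentane-1-carboxylate (methyl pulegenate; both C1 epimers), via pulegone dibromide 2 (not isolated)
Conditions: Br2, NaHCO3, Et2O, −10 °C; then NaOMe, MeOH, reflux
Reagents that add atoms: sodium methoxide [Na+].[O-]C; bromine BrBr (its atoms stay only in 2)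
Why: Bromine adds to the tetrasubstituted alkene and methoxide then causes a Favorskii ring contraction (cyclopropanone from the C6 enolate, opening with loss of the second bromide to restore the isopropylidene group); the methyl-bearing stereocentre is not touched.

Step 2
Reactants: 3 methyl pulegenate
Product: 4 methyl (1S,2R)-2-methyl-5-oxocyclopentane-1-carboxylate (trans keto form; C1 epimerisable)
Conditions: O3, CH2Cl2/MeOH, −78 °C; then Me2S
Reagents that add atoms: ozone O=[O+][O-]
Why: Ozonolysis of the exocyclic tetrasubstituted alkene with reductive work-up gives the ring ketone; the ester-bearing carbon equilibrates through the enol, so both epimers of 3 converge.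

Step 3
Reactants: 4 keto ester; 5 allyl bromide
Product: 6 methyl (1R,2R)-2-methyl-5-oxo-1-(prop-2-en-1-yl)cyclopentane-1-carboxylate
Conditions: K2CO3, acetone, reflux
Reagents that add atoms: none
Why: C-alkylation of the β-keto ester enolate; the carbon between the carbonyl groups is the only acidic site, so the allyl group is placed regiospecifically, mainly anti to the neighbouring methyl group (this centre is not kept).

Step 4
Reactants: 6 allylated keto ester
Product: 7 (2S,3R)-3-methyl-2-(prop-2-en-1-yl)cyclopentan-1-one
Conditions: LiCl, H2O, DMSO, 150 °C
Reagents that add atoms: none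
Why: Krapcho dealkoxycarbonylation (chloride demethylates the ester, the carboxylate loses CO2); protonation of the enolate and equilibration should give the more stable trans-2,3-disubstituted ketone.

Step 5
Reactants: 7 trans-2-allyl-3-methylcyclopentanone
Product: 9 (4R,5S)-4-methyl-5-(prop-2-en-1-yl)cyclopent-2-en-1-one, via kinetic silyl enol ether 8 (not isolated)
Conditions: LiN(iPr)2, THF, −78 °C; TMSCl; then Pd(OAc)2, MeCN, rt
Reagents that add atoms: chlorotrimethylsilane C[Si](C)(C)Cl (its atoms stay only in 8)
Why: Kinetic deprotonation at the unsubstituted CH2 gives the less substituted silyl enol ether, and Saegusa–Ito oxidation (oxa-π-allylpalladium, β-hydride elimination) places the double bond on that side only; the isolated allyl group should not interfere.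

Step 6
Reactants: 9 enone
Product: 10 (1R,3S,4S,5R)-4-methyl-3-(prop-2-en-1-yl)-6-oxabicyclo[3.1.0]hexan-2-one
Conditions: 30% aq. H2O2, NaOH (cat.), MeOH, −20 to 0 °C
Reagents that add atoms: hydrogen peroxide OO
Why: Weitz–Scheffer nucleophilic epoxidation; hydroperoxide adds to the β-carbon anti to the adjacent methyl group and the enolate closes the ring, while the unactivated terminal alkene does not react; the epoxide configuration is lost in step 7.

Step 7
Reactants: 10 epoxy ketone
Product: 11 (4R,5S)-2-methoxy-4-methyl-5-(prop-2-en-1-yl)cyclopent-2-en-1-one
Conditions: NaOMe, MeOH, 0 °C to rt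
Reagents that add atoms: sodium methoxide [Na+].[O-]C (methanol CO is the net source)
Why: Conversion of an α,β-epoxy ketone into an α-alkoxy enone: methoxide opens the epoxide at the carbon next to the carbonyl group and the β-hydroxy ketone dehydrates by E1cB; low temperature is chosen to limit deprotonation at the methyl-bearing γ-carbon, and the allyl-bearing carbon settles trans.

Step 8
Reactants: 12 4-bromo-1,2-dimethoxybenzene
Product: 13 (3,4-dimethoxyphenyl)magnesium bromide (THF solution)
Conditions: Mg turnings, I2 (cat.), THF, 40 °C
Reagents that add atoms: magnesium [Mg]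
Why: Grignard formation by insertion of magnesium into the aryl–bromine bond; the methoxy groups are inert.

Step 9
Reactants: 14 1,1,2-trimethoxyethane
Product: 16 2-methoxyprop-2-enal (2-methoxyacrolein), via methoxyacetaldehyde 15 (not isolated)
Conditions: 1 M aq. HCl, 50 °C; then NaOAc (to pH 5), 37% aq. HCHO, pyrrolidine (10 mol%), EtCO2H (10 mol%), 45 °C; distillation
Reagents that add atoms: formaldehyde C=O
Why: Acid hydrolysis of the dimethyl acetal gives 15, and amine-catalysed Mannich condensation with formaldehyde followed by loss of the amine (α-methylenation of an aldehyde) gives the 2-alkoxy enal, which is distilled and used at once.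

Step 10
Reactants: 11 methoxy enone; 13 aryl Grignard reagent; 16 2-methoxyacrolein
Product: 18 (2S,3R,4S,5S)-4-(3,4-dimethoxyphenyl)-5-[(1S)-1-hydroxy-2-methoxyprop-2-en-1-yl]-5-methoxy-3-methyl-2-(prop-2-en-1-yl)cyclopentan-1-one, via arylated silyl enol ether 17 (not isolated)
Conditions: 13 (1.3 equiv), CuBr·SMe2 (10 mol%), TMSCl (2 equiv), THF, −78 to −40 °C; volatiles removed in the flask, CH2Cl2; 16 (2 equiv), BF3·OEt2 (1.5 equiv), −78 °C; aq. NaHCO3
Reagents that add atoms: chlorotrimethylsilane C[Si](C)(C)Cl (its atoms stay only in 17)
Why: Copper-catalysed conjugate addition of 13, accelerated by TMSCl because the 2-methoxy enone is a weak acceptor, places the aryl group on C6 anti to the C7 methyl group, as expected for 4-substituted cyclopentenones, and the enolate is caught as the tetrasubstituted silyl enol ether 17, whose position (C8=C5) and geometry are fixed by the ring and the methoxy group. In the same flask BF3·OEt2 activates 16 and 17 attacks the aldehyde carbon through C5 in a Mukaiyama aldol addition, so the C6–aryl and C4–C5 bonds form in one operation and no ring is closed; the closest known reaction type is the three-component conjugate addition–enolate trapping–aldol coupling on cyclopentenones. C6 is controlled by the neighbouring C7 methyl group, and C5 by the new C6 aryl group: the aldehyde enters the enol ether face opposite to the aryl group, which leaves the methoxy group cis and the side chain trans to the aryl group. C4 is controlled by the topology of the transition state: the aldehyde hydrogen must sit over the ring, because that face also carries the C7 methyl group, and an open antiperiplanar arrangement then keeps the BF3-bound oxygen away from the two enol oxygens and should give the (1S)-carbinol. A metal-bridged six-membered transition state would instead hold the aldehyde oxygen between those two oxygens and lead to the C4 epimer, which is why the aldol is run on the silyl enol ether and not on a zinc or magnesium enolate. The step needs 1,4- and not 1,2-addition of the aryl group (copper and TMSCl), 1,2- and not 1,4-attack on 16 (its β-carbon is deactivated by the 2-methoxy group) and a single enolate position (17 is never equilibrated).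

Step 11
Reactants: 18 aldol
Product: 19 (1S)-1-[(1S,2S,3R,4S)-2-(3,4-dimethoxyphenyl)-1-methoxy-3-methyl-5-oxo-4-(prop-2-en-1-yl)cyclopentyl]-2-methoxyprop-2-en-1-yl acetate
Conditions: Ac2O, DMAP, Et3N, CH2Cl2, 0 °C to rt
Reagents that add atoms: acetic anhydride CC(=O)OC(C)=O
Why: DMAP-catalysed acylation of the hindered secondary alcohol without forming an alkoxide, so retro-aldol cleavage is avoided; C4 is not touched and the ester blocks fragmentation in step 12.

Step 12
Reactants: 19 acetate
Product: 20 (1S,4S,5S,6S,7R)-6-(3,4-dimethoxyphenyl)-3,5-dimethoxy-7-methyl-8-oxo-1-(prop-2-en-1-yl)bicyclo[3.2.1]oct-2-en-4-yl acetate (numbering: C1 allyl bridgehead)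
Conditions: Mn(OAc)3 (2.2 equiv), Cu(OAc)2 (1 equiv), KOAc, AcOH/Ac2O, 80 °C, argon
Reagents that add atoms: none
Why: Oxidative free-radical cyclisation of an unsaturated ketone, as established for 2-allylcycloalkanones: the manganese enolate at C1, the only enolisable position, gives the tertiary α-keto radical, which closes 6-endo on the terminal carbon C2 of the electron-rich enol ether (5-exo attack on the methoxy-bearing carbon is polarity-mismatched and would give a norbornanone), and the α-methoxy radical at C3 is oxidised by Cu(OAc)2 and loses a proton from C2 to give the C2=C3 enol ether. C1 is set by ring constraint, since the bridge can only form on the face that carries the C5 side chain; acetate buffer and exclusion of water protect the two enol ethers, which are deactivated towards protonation by the adjacent acetoxy carbon.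

## Compound list

1 | (R)-pulegone, (5R)-5-methyl-2-(propan-2-ylidene)cyclohexan-1-one | C[C@@H]1CCC(=C(C)C)C(=O)C1 | starting material
2 | (5R)-2-bromo-2-(2-bromopropan-2-yl)-5-methylcyclohexan-1-one (pulegone dibromide, C2 epimers) | C[C@@H]1CCC(Br)(C(C)(C)Br)C(=O)C1 | intermediate (not isolated)
3 | methyl (5R)-5-methyl-2-(propan-2-ylidene)cyclopentane-1-carboxylate (C1 epimers) | C[C@@H]1CCC(=C(C)C)C1C(=O)OC | intermediate
4 | methyl (1S,2R)-2-methyl-5-oxocyclopentane-1-carboxylate (trans; C1 epimerisable) | C[C@@H]1CCC(=O)[C@H]1C(=O)OC | intermediate
5 | allyl bromide, 3-bromoprop-1-ene | C=CCBr | starting material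
6 | methyl (1R,2R)-2-methyl-5-oxo-1-(prop-2-en-1-yl)cyclopentane-1-carboxylate | C[C@@H]1CCC(=O)[C@]1(CC=C)C(=O)OC | intermediate
7 | (2S,3R)-3-methyl-2-(prop-2-en-1-yl)cyclopentan-1-one | C=CC[C@H]1[C@H](C)CCC1=O | intermediate
8 | trimethyl{[(4R,5S)-4-methyl-5-(prop-2-en-1-yl)cyclopent-1-en-1-yl]oxy}silane | C=CC[C@H]1[C@H](C)CC=C1O[Si](C)(C)C | intermediate (not isolated)
9 | (4R,5S)-4-methyl-5-(prop-2-en-1-yl)cyclopent-2-en-1-one | C=CC[C@H]1[C@H](C)C=CC1=O | intermediate
10 | (1R,3S,4S,5R)-4-methyl-3-(prop-2-en-1-yl)-6-oxabicyclo[3.1.0]hexan-2-one | C=CC[C@H]1[C@H](C)[C@H]2O[C@H]2C1=O | intermediate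
11 | (4R,5S)-2-methoxy-4-methyl-5-(prop-2-en-1-yl)cyclopent-2-en-1-one | C=CC[C@H]1[C@H](C)C=C(OC)C1=O | intermediate (precursor of the key step)
12 | 4-bromo-1,2-dimethoxybenzene | COc1ccc(Br)cc1OC | starting material
13 | (3,4-dimethoxyphenyl)magnesium bromide | COc1ccc([Mg]Br)cc1OC | intermediate (precursor of the key step)
14 | 1,1,2-trimethoxyethane | COCC(OC)OC | starting material
15 | methoxyacetaldehyde | COCC=O | intermediate (not isolated)
16 | 2-methoxyprop-2-enal | C=C(OC)C=O | intermediate (precursor of the key step)
17 | {[(3S,4S,5S)-3-(3,4-dimethoxyphenyl)-2-methoxy-4-methyl-5-(prop-2-en-1-yl)cyclopent-1-en-1-yl]oxy}trimethylsilane | C=CC[C@H]1[C@H](C)[C@@H](c2ccc(OC)c(OC)c2)C(OC)=C1O[Si](C)(C)C | intermediate (not isolated)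
18 | (2S,3R,4S,5S)-4-(3,4-dimethoxyphenyl)-5-[(1S)-1-hydroxy-2-methoxyprop-2-en-1-yl]-5-methoxy-3-methyl-2-(prop-2-en-1-yl)cyclopentan-1-one | C=CC[C@H]1[C@H](C)[C@@H](c2ccc(OC)c(OC)c2)[C@](OC)([C@@H](O)C(OC)=C)C1=O | intermediate (product of the key step)
19 | (1S)-1-[(1S,2S,3R,4S)-2-(3,4-dimethoxyphenyl)-1-methoxy-3-methyl-5-oxo-4-(prop-2-en-1-yl)cyclopentyl]-2-methoxyprop-2-en-1-yl acetate | C=CC[C@H]1[C@H](C)[C@@H](c2ccc(OC)c(OC)c2)[C@](OC)([C@@H](OC(C)=O)C(OC)=C)C1=O | intermediate
20 | (1S,4S,5S,6S,7R)-6-(3,4-dimethoxyphenyl)-3,5-dimethoxy-7-methyl-8-oxo-1-(prop-2-en-1-yl)bicyclo[3.2.1]oct-2-en-4-yl acetate | C=CC[C@]12C=C(OC)[C@H](OC(C)=O)[C@](OC)(C1=O)[C@H](c1ccc(OC)c(OC)c1)[C@H]2C | target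

## Step count and least certain steps

Total: 12 steps. Longest linear sequence: 10 steps (steps 1–7 and 10–12, from 1). Steps 8 and 9 prepare the two other components of the key step.

**Step 10 (key step).** Three things may go wrong.
- Selectivity at the carbinol carbon may be poor if a synclinal arrangement, with the aldehyde oxygen between the two enol oxygens, competes with the antiperiplanar one.
- The conjugate addition to the electron-rich enone may be incomplete, or 17 may be protodesilylated before the aldol.
- The enal may be attacked at its β-carbon, or its enol ether may be lost under the Lewis acid.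

Fallback: the carbinol configuration is set by a hydride reduction and not in the C–C bond formation. Starting from 11, the stoichiometric arylcopper reagent from 13 and CuBr·SMe2 is added in THF at −78 °C without silyl chloride. The enolate is transmetalated with ZnCl2 and treated with 16. The metal-bridged transition state should give mainly the epimeric aldol (2S,3R,4S,5S)-4-(3,4-dimethoxyphenyl)-5-[(1R)-1-hydroxy-2-methoxyprop-2-en-1-yl]-5-methoxy-3-methyl-2-(prop-2-en-1-yl)cyclopentan-1-one F1. Oxidation with Dess–Martin periodinane (NaHCO3, CH2Cl2) gives the non-enolisable diketone (2S,3R,4S,5R)-4-(3,4-dimethoxyphenyl)-5-methoxy-5-(2-methoxyprop-2-enoyl)-3-methyl-2-(prop-2-en-1-yl)cyclopentan-1-one F2. Reduction with Zn(BH4)2 in Et2O at −78 °C should hold the two carbonyl groups in a six-membered chelate; hydride then enters from the face away from the cyclopentane ring and gives 18, where the sequence rejoins the route. Any F1 formed as a by-product in step 10 can be recycled in the same way.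

**Step 12.** Four things may go wrong.
- The enol ether of 19 or of 20 may be solvolysed in hot acetic acid.
- The oxocarbenium ion at C3 may be captured by acetate or water, leading to a C3 ketone and not the enol ether.
- The hindered ketone may enolise slowly.
- The tertiary radical may be oxidised by divalent copper before it cyclises.

Fallback: the oxidation is moved to non-acidic conditions through a preformed enol derivative. Starting from 19, soft enolisation (TMSOTf, Et3N, CH2Cl2, 0 °C) gives the silyl enol ether (1S)-1-[(1S,2S,3R)-2-(3,4-dimethoxyphenyl)-1-methoxy-3-methyl-4-(prop-2-en-1-yl)-5-(trimethylsilyloxy)cyclopent-4-en-1-yl]-2-methoxyprop-2-en-1-yl acetate F3. Its oxidative cyclisation with Cu(OTf)2 and Cu2O in MeCN at 0 °C (oxidative cyclisation of unsaturated silyl enol ethers) should give 20 directly.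

**Step 7.** Methoxide may remove the γ-hydrogen at the methyl-bearing carbon, which would move the double bond into the more substituted position and erase the stereocentre. The epoxide may also be opened at the β-carbon.

Fallback: the C–O bond is made by cross-coupling and not through the epoxide. Starting from 9, α-iodination (I2, pyridine, CH2Cl2) gives (4S,5S)-2-iodo-4-methyl-5-(prop-2-en-1-yl)cyclopent-2-en-1-one F4. Copper-catalysed etherification of the vinyl iodide with methanol (CuI, 3,4,7,8-tetramethyl-1,10-phenanthroline, Cs2CO3, toluene/MeOH, 80 °C) gives 11.

**Step 9.** The volatile enal may polymerise or be lost on isolation, and 15 may self-condense before the methylenation.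

Fallback: the aldehyde is made by oxidation of an allylic alcohol in organic solvent. Commercial methyl 2-methoxyprop-2-enoate F5 is reduced with iBu2AlH (CH2Cl2, −78 °C) to 2-methoxyprop-2-en-1-ol F6. This is oxidised with MnO2 in CH2Cl2, and the filtered solution of 16 is used directly in step 10.

## Further compounds

F1 | step 10 | (2S,3R,4S,5S)-4-(3,4-dimethoxyphenyl)-5-[(1R)-1-hydroxy-2-methoxyprop-2-en-1-yl]-5-methoxy-3-methyl-2-(prop-2-en-1-yl)cyclopentan-1-one | C=CC[C@H]1[C@H](C)[C@@H](c2ccc(OC)c(OC)c2)[C@](OC)([C@H](O)C(OC)=C)C1=O
F2 | step 10 | (2S,3R,4S,5R)-4-(3,4-dimethoxyphenyl)-5-methoxy-5-(2-methoxyprop-2-enoyl)-3-methyl-2-(prop-2-en-1-yl)cyclopentan-1-one | C=CC[C@H]1[C@H](C)[C@@H](c2ccc(OC)c(OC)c2)[C@](OC)(C(=O)C(OC)=C)C1=O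
F3 | step 12 | (1S)-1-[(1S,2S,3R)-2-(3,4-dimethoxyphenyl)-1-methoxy-3-methyl-4-(prop-2-en-1-yl)-5-(trimethylsilyloxy)cyclopent-4-en-1-yl]-2-methoxyprop-2-en-1-yl acetate | C=CCC=1[C@H](C)[C@@H](c2ccc(OC)c(OC)c2)[C@](OC)([C@@H](OC(C)=O)C(OC)=C)C=1O[Si](C)(C)C
F4 | step 7 | (4S,5S)-2-iodo-4-methyl-5-(prop-2-en-1-yl)cyclopent-2-en-1-one | C=CC[C@H]1[C@H](C)C=C(I)C1=O
F5 | step 9 | methyl 2-methoxyprop-2-enoate | C=C(OC)C(=O)OC
F6 | step 9 | 2-methoxyprop-2-en-1-ol | C=C(OC)CO
A1 | alternative 1 | dimethyl (2R,3R)-2-(3,4-dimethoxyphenyl)-3-methylcyclopropane-1,1-dicarboxylate (aryl and methyl cis) | COC(=O)C1(C(=O)OC)[C@H](C)[C@@H]1c1ccc(OC)c(OC)c1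
A2 | alternative 1 | [(1,2-dimethoxyethenyl)oxy]trimethylsilane | COC=C(OC)O[Si](C)(C)C
A3 | alternative 1 | dimethyl (3S,4S,5R)-4-(3,4-dimethoxyphenyl)-3-methoxy-5-methyl-2-oxocyclopentane-1,1-dicarboxylate | COC(=O)C1(C(=O)OC)[C@H](C)[C@@H](c2ccc(OC)c(OC)c2)[C@H](OC)C1=O
A4 | alternative 2 | (2S)-2-[(1S)-1-(3,4-dimethoxyphenyl)prop-2-en-1-yl]-2-methoxy-4-(phenylselanyl)-4-(prop-2-en-1-yl)cyclohexane-1,3-dione (C4 epimers) | C=CCC1([Se]c2ccccc2)CCC(=O)[C@](OC)(C1=O)[C@H](c1ccc(OC)c(OC)c1)C=C
A5 | alternative 2 | (1S,5S,6S,7R)-6-(3,4-dimethoxyphenyl)-5-methoxy-7-methyl-1-(prop-2-en-1-yl)bicyclo[3.2.1]octane-4,8-dione (target numbering) | C=CC[C@]12CCC(=O)[C@](OC)(C1=O)[C@H](c1ccc(OC)c(OC)c1)[C@H]2C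
A6 | alternative 3 | (2S,3S,3aS)-2-(3,4-dimethoxyphenyl)-5,7-dimethoxy-3-methyl-3a-(prop-2-en-1-yl)-3,3a-dihydro-1-benzofuran-6(2H)-one | C=CC[C@]12C=C(OC)C(=O)C(OC)=C1O[C@H](c1ccc(OC)c(OC)c1)[C@H]2C
A7 | alternative 3 | (1S,5R,6S,7R)-6-(3,4-dimethoxyphenyl)-3,5-dimethoxy-7-methyl-1-(prop-2-en-1-yl)bicyclo[3.2.1]oct-2-ene-4,8-dione (target numbering) | C=CC[C@]12C=C(OC)C(=O)[C@](OC)(C1=O)[C@H](c1ccc(OC)c(OC)c1)[C@H]2C
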